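**Retrosynthetic overview** (germacranolide locants: ring carbons C1–C10, lactone carbons C11–C13)
1. The ten-membered carbocycle is closed last, at C3–C4, by an intramolecular Nozaki–Hiyama–Kishi reaction of enal/alkenyl iodide 15; 15 comes from vinyl carbinol 14 by cross-metathesis.
2. The cis-fused α-methylene-γ-butyrolactone is formed first: chiral Brønsted acid-catalysed 2-(methoxycarbonyl)allylboration/lactonisation of (Z)-3-iodobut-2-enal 4 with boronate 12 makes C6–C7 and sets C6 and C7.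
3. Boronate 12 comes from lactol 9 by iodo-Wittig olefination, C8 angeloylation and Negishi borylmethylation.
4. Lactol 9 comes from aldol 7 by chelation-controlled vinyl addition (C10) and acetal hydrolysis; 7 is the D-proline aldol of acetone with 2,2-dimethoxyacetaldehyde (first stereocentre, C8).
5. Aldehyde 4 comes from but-2-yn-1-ol by hydroalumination–iodination and oxidation.

Assumption: the SMILES is taken literally (1E,4Z; 3S,6S,7R,8S,10S; cis-fused 6,12-lactone); small reagents are given under "Reagents that add atoms" and carry no compound number.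

**Step 1**
Reactants: 1 but-2-yn-1-ol
Product: 3 (2Z)-3-iodobut-2-en-1-ol, via cyclic alkenylalanate 2 (not isolated)
Conditions: NaAlH2(OCH2CH2OMe)2 (1.5 equiv), THF, 0 → 23 °C; then I2, THF, −78 → 0 °C
Reagents that add atoms: iodine, II
Why: hydroxyl-directed trans-hydroalumination puts aluminium on C3 cis to the CH2O group and iodinolysis of the C–Al bond goes with retention (hydroalumination–iodination), fixing the Z geometry of the later 4Z olefin.

**Step 2**
Reactants: 3 (2Z)-3-iodobut-2-en-1-ol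
Product: 4 (2Z)-3-iodobut-2-enal
Conditions: MnO2 (15 equiv), CH2Cl2, 23 °C, dark
Reagents that add atoms: none
Why: MnO2 oxidation of the allylic alcohol is neutral and does not isomerise the Z-iodoalkene; the enal is used fresh.

**Step 3**
Reactants: 5 acetone; 6 2,2-dimethoxyacetaldehyde
Product: 7 (4S)-4-hydroxy-5,5-dimethoxypentan-2-one
Conditions: D-proline (20 mol %), acetone/DMSO (4:1), 4 °C
Reagents that add atoms: none
Why: proline-catalysed direct asymmetric aldol reaction (enamine catalysis); the D-proline enamine of acetone adds to the Si face of the non-enolisable aldehyde through the acid-hydrogen-bonded chair transition state, setting the first stereocentre (future C8) as S.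

**Step 4**
Reactants: 7 (4S)-4-hydroxy-5,5-dimethoxypentan-2-one
Product: 8 (2S,4S)-1,1-dimethoxy-4-methylhex-5-ene-2,4-diol
Conditions: CH2=CHMgBr (3.5 equiv), THF, −78 → −40 °C
Reagents that add atoms: vinylmagnesium bromide, C=C[Mg]Br
Why: chelation-controlled Grignard addition; the magnesium alkoxide of the β-hydroxyl holds the ketone in a six-membered chelate and vinyl enters axially, anti to the carbinol substituent, giving the 1,3-anti diol (future C10 as S), with the minor syn isomer removed by chromatography.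

**Step 5**
Reactants: 8 (2S,4S)-1,1-dimethoxy-4-methylhex-5-ene-2,4-diol
Product: 9 (3S,5S)-5-ethenyl-5-methyloxolane-2,3-diol (lactol; both anomers)
Conditions: AcOH/H2O/THF (3:1:1), 45 °C
Reagents that add atoms: water, O
Why: acid-catalysed acetal hydrolysis, assisted by the tertiary hydroxyl, gives the five-membered lactol; the weak acid should spare the tertiary allylic alcohol, and neither stereocentre is touched.

**Step 6**
Reactants: 9 lactol
Product: 10 methyl (2Z,4S,6S)-4,6-dihydroxy-2-iodo-6-methylocta-2,7-dienoate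
Conditions: Ph3P=CHCO2Me (1.5 equiv), N-iodosuccinimide (1.5 equiv), CH2Cl2, −20 °C; then 9, toluene, 60 °C
Reagents that add atoms: methyl (triphenylphosphoranylidene)acetate, COC(=O)C=P(c1ccccc1)(c1ccccc1)c1ccccc1; N-iodosuccinimide, O=C1CCC(=O)N1I
Why: Wittig olefination of the open hydroxy-aldehyde form of the lactol with the stabilised α-iodo ylide made in the flask; reversible oxaphosphetane formation puts the chain trans to the ester (2Z), and the lactol form protects the α-hydroxy aldehyde from epimerisation.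

**Step 7**
Reactants: 10 iodo diol ester
Product: 11 methyl (2Z,4S,6S)-6-hydroxy-2-iodo-6-methyl-4-{[(2Z)-2-methylbut-2-enoyl]oxy}octa-2,7-dienoate
Conditions: angelic acid (1.5 equiv), 2,4,6-Cl3C6H2COCl, Et3N, toluene, 23 °C; then 10, 23 → 60 °C
Reagents that add atoms: angelic acid [(2Z)-2-methylbut-2-enoic acid], C/C=C(/C)C(=O)O
Why: Yamaguchi-type mixed-anhydride esterification without DMAP acylates only the secondary hydroxyl (the tertiary one is inert) and avoids angelate-to-tiglate isomerisation.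

**Step 8**
Reactants: 11 angelate iodoenoate
Product: 12 methyl (2E,4S,6S)-6-hydroxy-6-methyl-4-{[(2Z)-2-methylbut-2-enoyl]oxy}-2-[(4,4,5,5-tetramethyl-1,3,2-dioxaborolan-2-yl)methyl]octa-2,7-dienoate
Conditions: ICH2Bpin (2.5 equiv), Zn dust, THF, 23 °C; then 11, Pd(PPh3)4 (5 mol %), THF, 40 °C
Reagents that add atoms: 2-(iodomethyl)-4,4,5,5-tetramethyl-1,3,2-dioxaborolane, ICB1OC(C)(C)C(C)(C)O1
Why: Negishi cross-coupling of the alkenyl iodide with the (borylmethyl)zinc iodide proceeds under neutral conditions with retention of olefin geometry, giving the 2-(methoxycarbonyl)allyl boronate with the C8 substituent cis to CH2B.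

**Step 9**
Reactants: 12 allyl boronate; 4 (2Z)-3-iodobut-2-enal
Product: 14 (1S,3S)-3-hydroxy-1-[(2R,3R)-2-[(1Z)-2-iodoprop-1-en-1-yl]-4-methylidene-5-oxooxolan-3-yl]-3-methylpent-4-en-1-yl (2Z)-2-methylbut-2-enoate, via open-chain borate ester 13 (not isolated)
Conditions: (R)-3,3′-bis(2,4,6-triisopropylphenyl)-BINOL N-triflylphosphoramide (10 mol %), 4 Å MS, toluene, −20 °C, then 23 °C
Reagents that add atoms: none
Why: Proposed new method: the confined chiral N-triflylphosphoramide hydrogen-bonds a dioxaborolane oxygen of the electron-poor 2-(methoxycarbonyl)allyl boronate and the formyl C–H of 4, so the closed chair allylboration (C8 substituent cis to CH2B, hence cis C6–O/C7–C8) occurs on the Re face of the aldehyde under catalyst control, setting C6 and C7 as in the target whatever the bias of the C8 centre, and borate 13 lactonises on warming; the closest known reactions are chiral phosphoric acid-catalysed allylboration of aldehydes with simple allyl pinacol boronates (Re-face sense taken from there by analogy) and achiral triflic acid- or Sc(OTf)3-catalysed additions of 2-alkoxycarbonyl allylboronates that give α-methylene-γ-butyrolactones.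

**Step 10**
Reactants: 14 iodo vinyl-carbinol lactone
Product: 15 (1S,3S,4E)-3-hydroxy-1-[(2R,3R)-2-[(1Z)-2-iodoprop-1-en-1-yl]-4-methylidene-5-oxooxolan-3-yl]-3-methyl-6-oxohex-4-en-1-yl (2Z)-2-methylbut-2-enoate
Conditions: (E)-crotonaldehyde (10 equiv), RuCl2(H2IMes)(=CH-C6H4-2-OiPr) (second-generation Hoveyda–Grubbs catalyst, 10 mol %), CH2Cl2, 40 °C
Reagents that add atoms: (2E)-but-2-enal, C/C=C/C=O
Why: olefin cross-metathesis of the monosubstituted vinyl carbinol with the enal partner gives the E-enal with loss of propene; the 1,1-disubstituted acrylate, the trisubstituted iodoalkene and the angelate are too hindered or electron-poor to compete.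

**Step 11**
Reactants: 15 enal alkenyl iodide
Product: 16 target (1E,3S,4Z,6S,7R,8S,10S)-8-angeloyloxy-3,10-dihydroxygermacra-1,4,11(13)-trien-12,6-olide
Conditions: CrCl2 (10 equiv), NiCl2 (5 mol %), DMSO/THF (3:1), 2 mM, 23 °C
Reagents that add atoms: none
Why: intramolecular Nozaki–Hiyama–Kishi reaction; nickel-mediated conversion of the Z-alkenyl iodide into the alkenylchromium species (geometry retained) and chemoselective 1,2-addition to the enal close the ten-membered ring at C3–C4, with C3 set by macrocyclic control (3S is assumed here, not demonstrated).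

**Compound list**
1 | but-2-yn-1-ol | CC#CCO | starting material
2 | sodium 2,2-bis(2-methoxyethoxy)-3-methyl-2,5-dihydro-1,2-oxaluminol-2-uide (cyclic alkenylalanate) | CC1=CCO[Al-]1(OCCOC)OCCOC.[Na+] | intermediate
3 | (2Z)-3-iodobut-2-en-1-ol | C/C(I)=C/CO | intermediate
4 | (2Z)-3-iodobut-2-enal | C/C(I)=C/C=O | intermediate
5 | acetone | CC(C)=O | starting material
6 | 2,2-dimethoxyacetaldehyde | COC(OC)C=O | starting material
7 | (4S)-4-hydroxy-5,5-dimethoxypentan-2-one | CC(=O)C[C@H](O)C(OC)OC | intermediate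
8 | (2S,4S)-1,1-dimethoxy-4-methylhex-5-ene-2,4-diol | C=C[C@@](C)(O)C[C@H](O)C(OC)OC | intermediate
9 | (3S,5S)-5-ethenyl-5-methyloxolane-2,3-diol (anomeric mixture) | C=C[C@]1(C)C[C@H](O)C(O)O1 | intermediate
10 | methyl (2Z,4S,6S)-4,6-dihydroxy-2-iodo-6-methylocta-2,7-dienoate | C=C[C@@](C)(O)C[C@H](O)/C=C(\I)C(=O)OC | intermediate
11 | methyl (2Z,4S,6S)-6-hydroxy-2-iodo-6-methyl-4-{[(2Z)-2-methylbut-2-enoyl]oxy}octa-2,7-dienoate | C=C[C@@](C)(O)C[C@H](OC(=O)/C(C)=C\C)/C=C(\I)C(=O)OC | intermediate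
12 | methyl (2E,4S,6S)-6-hydroxy-6-methyl-4-{[(2Z)-2-methylbut-2-enoyl]oxy}-2-[(4,4,5,5-tetramethyl-1,3,2-dioxaborolan-2-yl)methyl]octa-2,7-dienoate | C=C[C@@](C)(O)C[C@H](OC(=O)/C(C)=C\C)/C=C(\CB1OC(C)(C)C(C)(C)O1)C(=O)OC | intermediate
13 | methyl (3S,4R,5Z)-3-[(1S,3S)-3-hydroxy-3-methyl-1-{[(2Z)-2-methylbut-2-enoyl]oxy}pent-4-en-1-yl]-6-iodo-2-methylidene-4-[(4,4,5,5-tetramethyl-1,3,2-dioxaborolan-2-yl)oxy]hept-5-enoate | C=C(C(=O)OC)[C@@H]([C@@H](OB1OC(C)(C)C(C)(C)O1)/C=C(/C)I)[C@@H](OC(=O)/C(C)=C\C)C[C@](C)(O)C=C | intermediate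
14 | (1S,3S)-3-hydroxy-1-[(2R,3R)-2-[(1Z)-2-iodoprop-1-en-1-yl]-4-methylidene-5-oxooxolan-3-yl]-3-methylpent-4-en-1-yl (2Z)-2-methylbut-2-enoate (oxolane C2 is the later C6; it reads R only because iodine changes the CIP ranking) | C=C1C(=O)O[C@@H](/C=C(/C)I)[C@H]1[C@@H](OC(=O)/C(C)=C\C)C[C@](C)(O)C=C | intermediate
15 | (1S,3S,4E)-3-hydroxy-1-[(2R,3R)-2-[(1Z)-2-iodoprop-1-en-1-yl]-4-methylidene-5-oxooxolan-3-yl]-3-methyl-6-oxohex-4-en-1-yl (2Z)-2-methylbut-2-enoate | C=C1C(=O)O[C@@H](/C=C(/C)I)[C@H]1[C@@H](OC(=O)/C(C)=C\C)C[C@](C)(O)/C=C/C=O | intermediate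
16 | (1E,3S,4Z,6S,7R,8S,10S)-8-[(2Z)-2-methylbut-2-enoyloxy]-3,10-dihydroxygermacra-1,4,11(13)-trien-12,6-olide (CNP0262559.5) | C=C1C(=O)O[C@H]2/C=C(/C)[C@@H](O)/C=C/[C@@](C)(O)C[C@H](OC(=O)/C(C)=C\C)[C@@H]12 | target

**Step count and risks**
Total step count: 11. Longest linear sequence: 9 steps (steps 3–11).

Most likely to fail, first: step 9, the proposed new allylboration (low rate with the ester-deactivated boronate, protodeboronation, or wrong facial sense). The fallback uses known chemistry, sets out from 11 (with 4) and comes back at 14. Stille coupling of 11 with Bu3SnCH2OH (Pd(PPh3)4, dioxane, 80 °C) gives methyl (2E,4S,6S)-6-hydroxy-2-(hydroxymethyl)-6-methyl-4-{[(2Z)-2-methylbut-2-enoyl]oxy}octa-2,7-dienoate F1. An Appel reaction (CBr4, PPh3, CH2Cl2, 0 °C) converts it into methyl (2Z,4S,6S)-2-(bromomethyl)-6-hydroxy-6-methyl-4-{[(2Z)-2-methylbut-2-enoyl]oxy}octa-2,7-dienoate F2. Indium-mediated Barbier allylation of 4 with F2 (indium powder, THF/H2O, 23 °C) passes through the Z-configured allylindium in a chair and gives the syn hydroxy ester methyl (3S,4R,5Z)-4-hydroxy-3-[(1S,3S)-3-hydroxy-3-methyl-1-{[(2Z)-2-methylbut-2-enoyl]oxy}pent-4-en-1-yl]-6-iodo-2-methylidenehept-5-enoate F3. F3 lactonises with PPTS in benzene at 50 °C to 14. Facial selectivity then rests on the C8 centre alone, so diastereomer separation is expected.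

Second: step 11, the ten-membered Nozaki–Hiyama–Kishi closure (yield and C3 configuration are both uncertain). The fallback sets out from 14 and comes back at 16, forming the ring at C1=C2 and setting C3 by reagent control. Carbonylative Stille coupling of 14 with Bu3SnCH=CH2 (CO 1 atm, PdCl2(PPh3)2, THF, 50 °C) gives (1S,3S)-3-hydroxy-3-methyl-1-[(2S,3R)-2-[(1Z)-2-methyl-3-oxopenta-1,4-dien-1-yl]-4-methylidene-5-oxooxolan-3-yl]pent-4-en-1-yl (2Z)-2-methylbut-2-enoate F4. Ring-closing metathesis with RuCl2(H2IMes)(PCy3)(=CHPh) (second-generation Grubbs catalyst, 1 mM, CH2Cl2, 40 °C) gives the macrocyclic cross-conjugated dienone (1E,4Z,6S,7R,8S,10S)-8-angeloyloxy-10-hydroxy-3-oxogermacra-1,4,11(13)-trien-12,6-olide F5. Corey–Bakshi–Shibata reduction ((R)-2-methyl-oxazaborolidine, BH3·SMe2, THF, −30 °C) gives the 3S alcohol 16.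

Third: step 4, the 1,3-anti vinyl addition (modest diastereoselectivity from the free magnesium alkoxide chelate). The fallback sets out from 7 and comes back at 8, replacing alkoxide direction by a rigid bidentate ether–ketone chelate. Protection with 4-methoxybenzyl trichloroacetimidate (PPTS cat., CH2Cl2) gives (4S)-5,5-dimethoxy-4-[(4-methoxyphenyl)methoxy]pentan-2-one F6. Cram-chelate addition (MgBr2·OEt2, then CH2=CHMgBr, CH2Cl2, −78 °C) gives (3S,5S)-6,6-dimethoxy-5-[(4-methoxyphenyl)methoxy]-3-methylhex-1-en-3-ol F7. DDQ (CH2Cl2/pH 7 buffer) then releases 8.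

**Further compounds**
F1 | step 9 | methyl (2E,4S,6S)-6-hydroxy-2-(hydroxymethyl)-6-methyl-4-{[(2Z)-2-methylbut-2-enoyl]oxy}octa-2,7-dienoate | C=C[C@@](C)(O)C[C@H](OC(=O)/C(C)=C\C)/C=C(\CO)C(=O)OC
F2 | step 9 | methyl (2Z,4S,6S)-2-(bromomethyl)-6-hydroxy-6-methyl-4-{[(2Z)-2-methylbut-2-enoyl]oxy}octa-2,7-dienoate | C=C[C@@](C)(O)C[C@H](OC(=O)/C(C)=C\C)/C=C(\CBr)C(=O)OC
F3 | step 9 | methyl (3S,4R,5Z)-4-hydroxy-3-[(1S,3S)-3-hydroxy-3-methyl-1-{[(2Z)-2-methylbut-2-enoyl]oxy}pent-4-en-1-yl]-6-iodo-2-methylidenehept-5-enoate | C=C(C(=O)OC)[C@@H]([C@@H](O)/C=C(/C)I)[C@@H](OC(=O)/C(C)=C\C)C[C@](C)(O)C=C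
F4 | step 11 | (1S,3S)-3-hydroxy-3-methyl-1-[(2S,3R)-2-[(1Z)-2-methyl-3-oxopenta-1,4-dien-1-yl]-4-methylidene-5-oxooxolan-3-yl]pent-4-en-1-yl (2Z)-2-methylbut-2-enoate | C=C1C(=O)O[C@@H](/C=C(/C)C(=O)C=C)[C@H]1[C@@H](OC(=O)/C(C)=C\C)C[C@](C)(O)C=C
F5 | step 11 | (1E,4Z,6S,7R,8S,10S)-8-[(2Z)-2-methylbut-2-enoyloxy]-10-hydroxy-3-oxogermacra-1,4,11(13)-trien-12,6-olide | C=C1C(=O)O[C@H]2/C=C(/C)C(=O)/C=C/[C@@](C)(O)C[C@H](OC(=O)/C(C)=C\C)[C@@H]12
F6 | step 4 | (4S)-5,5-dimethoxy-4-[(4-methoxyphenyl)methoxy]pentan-2-one | CC(=O)C[C@H](OCc1ccc(OC)cc1)C(OC)OC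
F7 | step 4 | (3S,5S)-6,6-dimethoxy-5-[(4-methoxyphenyl)methoxy]-3-methylhex-1-en-3-ol | C=C[C@@](C)(O)C[C@H](OCc1ccc(OC)cc1)C(OC)OC
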